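## Retrosynthetic overview

1. 19 ⇒ 16: the tetrahydrofuran bond O1–C7a (oxa-Michael) and the C4=C5(OMe) enol ether (epoxy ketone to methoxy enone) are both unravelled to an epoxy enone carbinol. 16 ⇒ epoxy aldehyde 12 + aryl bromide 13 (C2–aryl bond, Felkin–Anh).
2. 12 ⇒ dienone aldehyde 9 by removing the C4/C5 epoxide oxygen: the C2 aldehyde carries hydrogen peroxide to one enone arm.
3. 9 ⇒ phenol 5 + allylsilane 6 (C3a–allyl bond, para-dearomatisation); 5 ⇒ 4-acetoxystyrene 1 (C3 by asymmetric hydroformylation).
4. Structural feature used: C3a is quaternary, and its two ring arms, C4=C5(OMe) and C7a(O1)–C7, meet again at the C6 carbonyl and differ only in their oxygen atoms. The carbocycle is therefore a disguised symmetric 4-allyl-4-alkylcyclohexa-2,5-dienone, and C2 lies two atoms from C3a, within reach of C4 through a six-membered peroxide tether and of C7a through its own oxygen in a five-membered ring.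
5. Ring order: the carbocycle is the benzene ring of 1 (dearomatised in step 5); a temporary oxirane is added in step 8; the tetrahydrofuran closes last (step 10).

Key step: step 8

Remark: atoms are numbered throughout as in the benzofuran skeleton of 19 (O1, C2, C3, C3a, C4 to C7, C7a), also in open-chain precursors.

Assumption: (R,S)-BINAPHOS is taken to give the R aldehyde from the styrene, as the mirror image of the sense known for the (S,R) ligand; the configuration at C3 would be confirmed on alcohol 3 before going on.

## Route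

Step 1
Reactants: 1 4-acetoxystyrene
Product: 2 (R)-2-(4-acetoxyphenyl)propanal
Conditions: Rh(acac)(CO)2 (0.2 mol%), (R,S)-BINAPHOS (0.8 mol%), CO/H2 (1:1, 20 bar), benzene, 40 °C; crude used at once
Reagents that add atoms: carbon monoxide, [C-]#[O+]
Why: Rhodium-catalysed asymmetric hydroformylation of a styrene is branched-selective because the benzylic rhodium alkyl is favoured, the chiral phosphine–phosphite ligand fixes the face of hydride and formyl delivery so that C3 should be set as R, and the aryl acetate is inert to CO/H2.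

Step 2
Reactants: 2 (R)-2-(4-acetoxyphenyl)propanal
Product: 3 (R)-2-(4-acetoxyphenyl)propan-1-ol
Conditions: NaBH4, THF/EtOH, −20 °C, short; AcOH quench
Reagents that add atoms: none
Why: Borohydride reduction of the aldehyde is much faster than attack on the aryl acetate at low temperature, and reducing the crude aldehyde immediately removes the acidic benzylic α-hydrogen situation before C3 can racemise.

Step 3
Reactants: 3 (R)-2-(4-acetoxyphenyl)propan-1-ol
Product: 4 4-[(R)-1-(triisopropylsilyloxy)propan-2-yl]phenyl acetate
Conditions: i-Pr3SiCl, imidazole, DMF, rt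
Reagents that add atoms: triisopropylsilyl chloride, CC(C)[Si](Cl)(C(C)C)C(C)C
Why: Imidazole-promoted silylation of the only free hydroxyl is routine, and the triisopropylsilyl ether is chosen because it should survive carbonate methanolysis, the acidic fluorinated alcohol of step 5 and, if the reserve route is needed, dissolving-metal conditions.

Step 4
Reactants: 4 4-[(R)-1-(triisopropylsilyloxy)propan-2-yl]phenyl acetate
Product: 5 4-[(R)-1-(triisopropylsilyloxy)propan-2-yl]phenol
Conditions: K2CO3 (cat.), MeOH, 0 °C → rt
Reagents that add atoms: none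
Why: Zemplén-type transesterification cleaves the aryl acetate (phenoxide leaving group) far faster than it touches a primary triisopropylsilyl ether, and C3 carries no acidifying group under these conditions.

Step 5
Reactants: 5 4-[(R)-1-(triisopropylsilyloxy)propan-2-yl]phenol; 6 allyltrimethylsilane
Product: 7 4-allyl-4-[(R)-1-(triisopropylsilyloxy)propan-2-yl]cyclohexa-2,5-dien-1-one
Conditions: PhI(OAc)2 (1.1 equiv), 6 (4 equiv), (CF3)2CHOH, −10 → 0 °C; work-up and storage below rt
Reagents that add atoms: none
Why: Oxidative dearomatisation with umpolung of the ring: the trivalent iodine oxidant turns the phenol, in the cation-stabilising and weakly nucleophilic fluorinated alcohol, into a phenoxonium-type species that the allylsilane captures at the substituted para carbon in a Hosomi–Sakurai-like SE2′ step with loss of silicon; the two enone arms of the product are equivalent apart from C3, so no new stereocentre arises, and heat is avoided because 4-allyl dienones can aromatise by Cope rearrangement.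

Step 6
Reactants: 7 4-allyl-4-[(R)-1-(triisopropylsilyloxy)propan-2-yl]cyclohexa-2,5-dien-1-one
Product: 8 4-allyl-4-[(R)-1-hydroxypropan-2-yl]cyclohexa-2,5-dien-1-one
Conditions: HF·pyridine, pyridine, THF, 0 °C → rt
Reagents that add atoms: none
Why: Fluoride-induced Si–O cleavage in a pyridine-buffered, weakly acidic medium keeps the liberated primary alcohol protonated, so the 5-exo oxa-Michael addition onto the dienone that a basic fluoride source would trigger should be avoided.

Step 7
Reactants: 8 4-allyl-4-[(R)-1-hydroxypropan-2-yl]cyclohexa-2,5-dien-1-one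
Product: 9 (R)-2-(1-allyl-4-oxocyclohexa-2,5-dien-1-yl)propanal
Conditions: Dess–Martin periodinane, NaHCO3, CH2Cl2, 0 °C → rt
Reagents that add atoms: none
Why: Dess–Martin oxidation under bicarbonate buffering is neutral and fast, so the single enolisable hydrogen at C3 (next to a quaternary carbon) should not epimerise and the dienone is left untouched.

Step 8
Reactants: 9 (R)-2-(1-allyl-4-oxocyclohexa-2,5-dien-1-yl)propanal
Product: 12 (R)-2-[(1S,2R,6S)-2-allyl-5-oxo-7-oxabicyclo[4.1.0]hept-3-en-2-yl]propanal, via peroxyhemiacetal 10 (not isolated), via 1,2-dioxane enolate 11 (not isolated)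
Conditions: urea·H2O2 (1.05 equiv), DBU (0.2 equiv), THF, −30 → 0 °C; AcOH quench, aq. Na2S2O3 wash; crude used directly
Reagents that add atoms: urea–hydrogen peroxide adduct, NC(N)=O.OO
Why: Proposed new method: hydrogen peroxide adds reversibly to the aldehyde of 9 to give peroxyhemiacetal 10, whose hydroperoxide anion adds 6-exo-trig to C4 of one enone arm through a chair made of C3a, C3, C2, O, O and C4 to give enolate 11; the enolate carbon C5 then attacks the proximal peroxide oxygen (3-exo-tet) and expels the hemiacetal alkoxide, which collapses back to the aldehyde, so the aldehyde serves as a recyclable tether. The closest known reactions are the Weitz–Scheffer epoxidation of enones by hydroperoxide and geminal-hydroperoxide anions and the hemiacetal- or peroxyhemiacetal-tethered oxa-Michael desymmetrisations of 4,4-disubstituted cyclohexa-2,5-dienones; new here is the use of a substrate aldehyde to carry the peroxide to one diastereotopic arm. The oxirane closes on the face of the ring that carries the C3 chain because the oxygen is delivered from that chain, which fixes C4 and C5 relative to C3a. C3a becomes a stereocentre through the choice of arm, and C3 should control it: with the tether on the allyl side of the attacked arm (obtuse approach to C4, away from C5), the R configuration at C3 lets the methyl group sit equatorial and outward with the C3 hydrogen over the ring only for attack on the arm that leads to 12, whereas attack on the other arm would force the methyl group axially over the dienone. The step also needs mono-epoxidation without untethered background reaction; one equivalent of peroxide, the sluggishness of a cross-conjugated dienone towards free hydroperoxide under amine-base conditions and the effective molarity of the tether should secure both, and the peroxyhemiacetal form cannot enolise and so shields C3.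

Step 9
Reactants: 12 (R)-2-[(1S,2R,6S)-2-allyl-5-oxo-7-oxabicyclo[4.1.0]hept-3-en-2-yl]propanal; 13 4-bromo-1,2-dimethoxybenzene
Product: 16 (1S,5R,6S)-5-allyl-5-[(1S,2R)-1-(3,4-dimethoxyphenyl)-1-hydroxypropan-2-yl]-7-oxabicyclo[4.1.0]hept-3-en-2-one, via 3,4-dimethoxyphenyllithium 14 (not isolated), via (3,4-dimethoxyphenyl)titanium triisopropoxide 15 (not isolated)
Conditions: 13, n-BuLi, THF, −78 °C; ClTi(OiPr)3, −78 → −40 °C; then 12, −78 → −30 °C; pH 7 phosphate buffer
Reagents that add atoms: none
Why: Bromine–lithium exchange and transmetallation give a non-basic aryl reagent of tetravalent titanium that adds to aldehydes much faster than to ketones, enones or epoxides, and Felkin–Anh control (quaternary C3a as the large group anti to the incoming aryl, methyl inside, hydrogen outside) should set C2 as S, which places the aryl group cis to the C3 methyl once the ring is closed.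

Step 10
Reactants: 16 (1S,5R,6S)-5-allyl-5-[(1S,2R)-1-(3,4-dimethoxyphenyl)-1-hydroxypropan-2-yl]-7-oxabicyclo[4.1.0]hept-3-en-2-one
Product: 19 CNP0174038.1 (2S,3R,3aR,7aS)-3a-allyl-2-(3,4-dimethoxyphenyl)-5-methoxy-3-methyl-3,3a,7,7a-tetrahydro-1-benzofuran-6(2H)-one, via epoxy hexahydrobenzofuranone 17 (not isolated), via 4-hydroxy-5-methoxy ketone 18 (not isolated)
Conditions: NaOMe (3 equiv), MeOH, 0 °C → rt
Reagents that add atoms: sodium methoxide, C[O-].[Na+]
Why: The C2 alkoxide adds 5-exo-trig to C7a, the only enone β-carbon left, from the face on which the side chain sits (cis ring fusion, C7a S), after which methoxide opens the α,β-epoxy ketone at the carbonyl-activated C5 with inversion and the β-hydroxy ketone loses the C4 hydroxyl by E1cB (the classical epoxy ketone to α-methoxy enone conversion); the C4/C5 stereocentres are erased, a retro-oxa-Michael can only return the same cis-fused compound, and the alkoxide cannot open the oxirane at C4 because it lies on the same face as the epoxide oxygen.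

## Compound list

1 | 4-acetoxystyrene | CC(=O)Oc1ccc(C=C)cc1 | starting material
2 | (R)-2-(4-acetoxyphenyl)propanal | C[C@@H](C=O)c1ccc(OC(C)=O)cc1 | intermediate
3 | (R)-2-(4-acetoxyphenyl)propan-1-ol | C[C@@H](CO)c1ccc(OC(C)=O)cc1 | intermediate
4 | 4-[(R)-1-(triisopropylsilyloxy)propan-2-yl]phenyl acetate | C[C@@H](CO[Si](C(C)C)(C(C)C)C(C)C)c1ccc(OC(C)=O)cc1 | intermediate
5 | 4-[(R)-1-(triisopropylsilyloxy)propan-2-yl]phenol | C[C@@H](CO[Si](C(C)C)(C(C)C)C(C)C)c1ccc(O)cc1 | intermediate
6 | allyltrimethylsilane | C=CC[Si](C)(C)C | starting material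
7 | 4-allyl-4-[(R)-1-(triisopropylsilyloxy)propan-2-yl]cyclohexa-2,5-dien-1-one | C[C@@H](CO[Si](C(C)C)(C(C)C)C(C)C)C1(CC=C)C=CC(=O)C=C1 | intermediate
8 | 4-allyl-4-[(R)-1-hydroxypropan-2-yl]cyclohexa-2,5-dien-1-one | C[C@@H](CO)C1(CC=C)C=CC(=O)C=C1 | intermediate
9 | (R)-2-(1-allyl-4-oxocyclohexa-2,5-dien-1-yl)propanal | C[C@@H](C=O)C1(CC=C)C=CC(=O)C=C1 | intermediate
10 | (2R)-2-(1-allyl-4-oxocyclohexa-2,5-dien-1-yl)-1-hydroperoxypropan-1-ol (peroxyhemiacetal, either configuration at C2) | C[C@@H](C(O)OO)C1(CC=C)C=CC(=O)C=C1 | intermediate (not isolated)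
11 | 1,2-dioxane enolate: C2 peroxide oxygen bonded to C4 on the face of the C3 chain, dienolate over C5, C6, C7, C7a | C[C@H]1C(O)OO[C@@H]2C=C([O-])C=C[C@]12CC=C | intermediate (not isolated)
12 | (R)-2-[(1S,2R,6S)-2-allyl-5-oxo-7-oxabicyclo[4.1.0]hept-3-en-2-yl]propanal (oxirane on the face of the propanal chain) | C[C@@H](C=O)[C@@]1(CC=C)C=CC(=O)[C@H]2O[C@@H]12 | intermediate
13 | 4-bromo-1,2-dimethoxybenzene | COc1ccc(Br)cc1OC | starting material
14 | 3,4-dimethoxyphenyllithium | [Li]c1ccc(OC)c(OC)c1 | intermediate (not isolated)
15 | (3,4-dimethoxyphenyl)titanium triisopropoxide | CC(C)O[Ti](OC(C)C)(OC(C)C)c1ccc(OC)c(OC)c1 | intermediate (not isolated)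
16 | (1S,5R,6S)-5-allyl-5-[(1S,2R)-1-(3,4-dimethoxyphenyl)-1-hydroxypropan-2-yl]-7-oxabicyclo[4.1.0]hept-3-en-2-one | C[C@@H]([C@H](O)c1ccc(OC)c(OC)c1)[C@@]1(CC=C)C=CC(=O)[C@H]2O[C@@H]12 | intermediate
17 | (2S,3R,3aS,4S,5S,7aS)-3a-allyl-2-(3,4-dimethoxyphenyl)-4,5-epoxy-3-methylhexahydro-1-benzofuran-6(2H)-one (cis-fused, oxirane on the face of C3 and O1) | C=CC[C@@]12[C@@H]3O[C@@H]3C(=O)C[C@@H]1O[C@H](c1ccc(OC)c(OC)c1)[C@@H]2C | intermediate (not isolated)
18 | (2S,3R,3aR,4S,5R,7aS)-3a-allyl-2-(3,4-dimethoxyphenyl)-4-hydroxy-5-methoxy-3-methylhexahydro-1-benzofuran-6(2H)-one | C=CC[C@@]12[C@H](O)[C@@H](OC)C(=O)C[C@@H]1O[C@H](c1ccc(OC)c(OC)c1)[C@@H]2C | intermediate (not isolated)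
19 | CNP0174038.1, (2S,3R,3aR,7aS)-3a-allyl-2-(3,4-dimethoxyphenyl)-5-methoxy-3-methyl-3,3a,7,7a-tetrahydro-1-benzofuran-6(2H)-one | C=CC[C@@]12C=C(OC)C(=O)C[C@@H]1O[C@H](c1ccc(OC)c(OC)c1)[C@@H]2C | target

## Step count and risks

Total step count: 10.
Longest linear sequence: 10 steps (1 → 19); 6 and 13 are bought and enter at steps 5 and 9.

**Risk 1: step 8 (the proposed new method).** The peroxyhemiacetal anion may fail to discriminate the two enone arms, or may break down by Baeyer–Villiger/Dakin-type oxidation of the aldehyde before it adds. The fallback uses known chemistry, sets out from aldehyde 9 and returns to the route at target 19.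
- Aldehyde 9 would be arylated first with aryltitanium 15 (made from 13 as in step 9, same Felkin–Anh sense) to give 4-allyl-4-[(1S,2R)-1-(3,4-dimethoxyphenyl)-1-hydroxypropan-2-yl]cyclohexa-2,5-dien-1-one F1.
- The hydroxyl of F1 would then be closed onto one enone arm by a desymmetrising 5-exo oxa-Michael addition under kinetic control with a cinchona-alkaloid-derived bifunctional thiourea, both pseudoenantiomeric catalysts being tested for the match with C2/C3. This should give (2S,3R,3aS,7aS)-3a-allyl-2-(3,4-dimethoxyphenyl)-3-methyl-3,3a,7,7a-tetrahydro-1-benzofuran-6(2H)-one F2; the arm isomer would be separated and returned to F1 by base-induced retro-oxa-Michael.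
- The remaining enone of F2 would be epoxidised by an ordinary untethered Weitz–Scheffer reaction (t-BuOOH, cat. DBU, CH2Cl2, 0 °C), expected from the convex allyl face, to give (2S,3R,3aS,4R,5R,7aS)-3a-allyl-2-(3,4-dimethoxyphenyl)-4,5-epoxy-3-methylhexahydro-1-benzofuran-6(2H)-one F3, the oxirane epimer of 17.
- NaOMe in MeOH as in step 10 would convert F3 into 19, since C4 and C5 lose their configuration in the opening/E1cB sequence.

**Risk 2: step 5.** The phenoxonium intermediate may be captured at an ortho carbon or by the solvent, or may lose the benzylic C3 proton to a quinone methide, in competition with attack at a para carbon that bears a branched substituent. The fallback builds the quaternary carbon by a sigmatropic shift instead of oxidative umpolung; it sets out from phenol 5 and returns at dienone 7.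
- Phenol 5 would be O-methylated (MeI, K2CO3, acetone) to (R)-1-methoxy-4-[1-(triisopropylsilyloxy)propan-2-yl]benzene F4.
- Birch reduction (Li, liquid NH3, t-BuOH, THF, −78 °C) would give (R)-1-methoxy-4-[1-(triisopropylsilyloxy)propan-2-yl]cyclohexa-1,4-diene F5.
- Mild enol ether hydrolysis (oxalic acid, aqueous MeOH) would give the β,γ-enone (R)-4-[1-(triisopropylsilyloxy)propan-2-yl]cyclohex-3-en-1-one F6.
- Kinetic α-allylation of its dienolate (KN(SiMe3)2, THF, −78 °C, then allyl bromide) would give 2-allyl-4-[(R)-1-(triisopropylsilyloxy)propan-2-yl]cyclohex-3-en-1-one F7 as a mixture at the new centre.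
- Heating (toluene, sealed tube, about 160 °C) would move the allyl group to the γ-carbon by a conjugation-driven Cope rearrangement, giving 4-allyl-4-[(R)-1-(triisopropylsilyloxy)propan-2-yl]cyclohex-2-en-1-one F8; its epimers at the quaternary carbon converge later.
- Saegusa–Ito dehydrogenation through {[4-allyl-4-[(R)-1-(triisopropylsilyloxy)propan-2-yl]cyclohexa-1,5-dien-1-yl]oxy}trimethylsilane F9 (LiN(iPr)2, Me3SiCl, THF, −78 °C; then Pd(OAc)2, MeCN, rt) would deliver 7.

**Risk 3: step 9.** Aryl transfer to a neopentyl-type, α-branched aldehyde may be slow, which would allow competing attack at the enone carbonyl or erosion of Felkin–Anh control. The fallback replaces substrate control by ligand-accelerated, catalyst-controlled aryl transfer from zinc; it sets out from aryllithium 14 (from 13) and aldehyde 12 and returns at carbinol 16.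
- 14 would be transmetallated with ZnCl2 (0.5 equiv) to bis(3,4-dimethoxyphenyl)zinc F10.
- F10 would be scrambled with Et2Zn to (3,4-dimethoxyphenyl)(ethyl)zinc F11.
- F11 would be added to 12 in toluene at 0 °C with 10 mol% of a chiral amino alcohol such as 3-exo-morpholinoisoborneol, using the enantiomer that reinforces the Felkin face and a diamine to mask the lithium salts. Only the aryl group transfers, and the zinc reagent does not touch the enone or the oxirane.

## Further compounds

F1 | step 8 | 4-allyl-4-[(1S,2R)-1-(3,4-dimethoxyphenyl)-1-hydroxypropan-2-yl]cyclohexa-2,5-dien-1-one | C[C@@H]([C@H](O)c1ccc(OC)c(OC)c1)C1(CC=C)C=CC(=O)C=C1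
F2 | step 8 | (2S,3R,3aS,7aS)-3a-allyl-2-(3,4-dimethoxyphenyl)-3-methyl-3,3a,7,7a-tetrahydro-1-benzofuran-6(2H)-one | C=CC[C@@]12C=CC(=O)C[C@@H]1O[C@H](c1ccc(OC)c(OC)c1)[C@@H]2C
F3 | step 8 | (2S,3R,3aS,4R,5R,7aS)-3a-allyl-2-(3,4-dimethoxyphenyl)-4,5-epoxy-3-methylhexahydro-1-benzofuran-6(2H)-one | C=CC[C@@]12[C@H]3O[C@H]3C(=O)C[C@@H]1O[C@H](c1ccc(OC)c(OC)c1)[C@@H]2C
F4 | step 5 | (R)-1-methoxy-4-[1-(triisopropylsilyloxy)propan-2-yl]benzene | C[C@@H](CO[Si](C(C)C)(C(C)C)C(C)C)c1ccc(OC)cc1
F5 | step 5 | (R)-1-methoxy-4-[1-(triisopropylsilyloxy)propan-2-yl]cyclohexa-1,4-diene | C[C@@H](CO[Si](C(C)C)(C(C)C)C(C)C)C1=CCC(OC)=CC1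
F6 | step 5 | (R)-4-[1-(triisopropylsilyloxy)propan-2-yl]cyclohex-3-en-1-one | C[C@@H](CO[Si](C(C)C)(C(C)C)C(C)C)C1=CCC(=O)CC1
F7 | step 5 | 2-allyl-4-[(R)-1-(triisopropylsilyloxy)propan-2-yl]cyclohex-3-en-1-one | C[C@@H](CO[Si](C(C)C)(C(C)C)C(C)C)C1=CC(CC=C)C(=O)CC1
F8 | step 5 | 4-allyl-4-[(R)-1-(triisopropylsilyloxy)propan-2-yl]cyclohex-2-en-1-one | C[C@@H](CO[Si](C(C)C)(C(C)C)C(C)C)C1(CC=C)C=CC(=O)CC1
F9 | step 5 | {[4-allyl-4-[(R)-1-(triisopropylsilyloxy)propan-2-yl]cyclohexa-1,5-dien-1-yl]oxy}trimethylsilane | C[C@@H](CO[Si](C(C)C)(C(C)C)C(C)C)C1(CC=C)C=CC(O[Si](C)(C)C)=CC1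
F10 | step 9 | bis(3,4-dimethoxyphenyl)zinc | COc1ccc([Zn]c2ccc(OC)c(OC)c2)cc1OC
F11 | step 9 | (3,4-dimethoxyphenyl)(ethyl)zinc | CC[Zn]c1ccc(OC)c(OC)c1
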